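# Proposed synthesis of gnetofuran A by a (4+1) annulation of a hydroxynitrostyrene with a benzylic sulfonium ylide

## The problem

Gnetofuran A (19) is a 2,3-dihydrobenzofuran. Its benzo ring (ring A) carries a methoxy group at C7 and an (E)-3,5-dihydroxystyryl arm (ring C) at C5; C2 carries a 4-hydroxy-3-methoxyphenyl (guaiacyl) ring (ring B) and C3 a hydroxymethyl group. The only stereocentres are the neighbours C2 and C3, trans to each other and (2R,3S), so a synthesis has to close the five-membered ring, place the two substituents across it and fix one absolute sense. The two centres are not equal. C2 is an ether carbon benzylic to a para-oxygenated ring, so its C2–O1 bond can ionise and re-close, and it tends to settle trans to whatever sits on C3. C3 is configurationally firm as long as its substituent is not a carbonyl group, so C3 is the centre to set with a catalyst and C2 can be left to follow. Once C3 bears an aldehyde or ester it can enolise and the enolate can expel the O1 phenoxide, so carbonyl oxidation states at that carbon must be passed without base. The free molecule holds three phenols, one of them para to C2 (quinone methide formation), and an electron-rich stilbene that tolerates neither hydrogenation nor strong acid; the two aryl methyl ethers rule out boron trihalides at the end. A short approach is possible because O1, C7a, C3a and C3 form a four-atom chain that exists ready-made in an ortho-hydroxy-β-nitrostyrene: phenol oxygen, two arene carbons and the alkene carbon next to ring A. The ring then lacks only C2, which bears nothing but hydrogen and ring B and can be delivered as a benzylic sulfonium ylide, nucleophilic first and electrophilic afterwards. The nitromethyl group left on C3 has the carbon count of the hydroxymethyl group, and C5, para to O1, can carry a bromine atom through the sequence as the anchor for the stilbene.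

## Retrosynthesis

**19 from 18.** The three phenolic O–H bonds are traced back to silyl ethers in 18: two tert-butyldimethylsilyl groups on ring C and a triisopropylsilyl group on ring B. Silyl ethers are chosen over benzyl or methyl ethers because the stilbene forbids hydrogenolysis and the methoxy groups forbid Lewis-acid dealkylation. One buffered fluoride treatment should release all three phenols. The forward step asks only that the phenoxides are not left basic.

**18 from 14 and 17.** The C5–vinyl bond is cut, leading to aryl bromide 14 and styrene 17 (Heck reaction). The neighbouring cut at the C=C bond (Wittig or phosphonate olefination) would need a formyl group at C5, which would compete with the aldehyde used to build the nitroalkene. A bromine atom is inert in every earlier step and is already present in the commercial aldehyde 1. The forward step must arylate the terminal alkene carbon with (E) selectivity, at an electron-rich bromide, beside a free primary alcohol and aryl silyl ethers.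

**14 from 13 from 12.** The hydroxymethyl group is traced, on the same carbon, to the carboxylic acid 13 and then to the nitromethyl group of 12. The path through the acid is preferred to the shorter-looking path through the aldehyde. A C3 aldehyde would have to survive a basic reduction while able to enolise and open the ring. The acid forms in weakly acidic medium and is reduced by an electrophilic hydride.

**12 from 3 and 9.** This is the key cut: the C2–C3 and O1–C2 bonds are broken together. It removes the ring and both stereocentres in one stroke and leaves two achiral pieces, nitrostyrene 3 and sulfonium salt 9, each derived from a vanillin-type aldehyde. Cutting O1–C2 with C3–C3a instead would demand a diazo ester on a homologated side chain. Cutting C3–C3a alone (ring contraction) would pass the stereocentre through strong acid. The forward reaction has to make the conjugate addition enantioselective and has to close through the phenoxide, not through the nitronate.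

**3 from 1 and 2.** The alkene is cut by a Henry condensation into 5-bromo-2-hydroxy-3-methoxybenzaldehyde 1 and nitromethane 2. Nitromethane supplies the carbon that ends as the hydroxymethyl carbon. Nothing is asked beyond the usual (E) selectivity of the dehydration.

**9 from 7 and 8, and 7 from 6, 5 and 4.** The S–C bond of 9 is cut to benzylic bromide 7 and tetrahydrothiophene 8. Bromide 7 goes back through alcohol 6 and silyl ether 5 to vanillin 4. The triisopropylsilyl group is chosen here because this oxygen must survive carbonate and a phenoxide in the annulation, where a tert-butyldimethylsilyl ether would be at risk.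

**17 from 16 from 15.** The terminal alkene is cut by Wittig methylenation to aldehyde 16, the bis-silyl ether of 3,5-dihydroxybenzaldehyde 15. Silyl protection is chosen so that ring C is unmasked in the same final step as ring B.

## Roads not taken

**Alternative 1: asymmetric Prins-type hydroxymethylation and cyclisation of a stilbene.**
- *Cut:* the O1–C2 bond together with the exocyclic C3–CH2OH bond.
- *Forward key step:* stilbene A2 would react with formaldehyde A3 under a confined chiral Brønsted acid. The alkene carbon next to ring A attacks the activated aldehyde, the cation at the ring-B benzylic carbon is caught by the ortho silyloxy oxygen, and loss of silyl gives dihydrobenzofuran A1.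
- *Merits:* the hydroxymethyl group arrives in its final oxidation state, which saves the two functional-group steps the chosen route spends on the nitromethyl group. Ring and both stereocentres form in one operation from a flat, easily made precursor.
- *Weak points:* C3 must be set by facial discrimination in an attack on the smallest possible aldehyde by a hindered, electron-rich 1,2-diaryl alkene. The para-silyloxybenzyl cation is long-lived, so oligomerisation and loss of silyl ethers to the strong acid compete. The new primary alcohol can react on with the aldehyde. The C5 ester of A1 still needs reduction, oxidation and olefination.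
- *Comparison:* in oxidation-state economy at C3 this road is better, and the step counts are close. The chosen plan sets against it a closer precedent (same acceptor class, same ring closure, only the ylide changed), a basic medium in which silyl ethers and electron-rich rings are at ease, and a C5 bromide that is used directly.

**Alternative 2: conjunctive cross-coupling on a vinylboron linchpin.**
- *Cut:* the C3–C3a bond and the C2–aryl bond; no ring bond is made in the key step.
- *Forward key step:* vinylboronic ester A5 and the ring-A aryllithium A6 give the boron ate complex A7. A chiral palladium catalyst couples A7 with the ring-B triflate A8: ring A shifts from boron to the α-carbon while palladium delivers ring B to the β-carbon, giving boronate A4.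
- *Merits:* this is an established enantioselective reaction type for aryl migrating groups and aryl triflates, so its precedent is better than that of the chosen key step. C3 is set under catalyst control, and the boron atom allows a stereospecific one-carbon homologation to the hydroxymethyl group.
- *Weak points:* the key step makes only one of the two stereocentres and closes no ring. C2 arrives as a methylene group and must later be oxidised next to an electron-rich ring and joined to O1. The migrating ring carries an ortho alkoxy group. The methoxymethyl ethers and the dioxolane call for acid late in the sequence, and the aldehyde still has to be olefinated, so the route is several steps longer.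
- *Comparison:* the key step is safer, the whole is weaker. Against its unproven step the chosen plan sets ring closure and both stereocentres in one operation and a shorter sequence.

**Alternative 3: ring contraction of a flavanone by a trivalent iodine reagent.**
- *Cut:* the C3–C3a bond.
- *Forward key step:* in flavanone A10, PhI(OAc)2 in acidic trimethyl orthoformate attacks the enol ether at C3, the ring-A carbon C4a migrates from C4 to C3, and C4 leaves the ring as a methyl ester, giving the trans ester A9.
- *Merits:* the reaction type is known on flavanones and gives trans esters, so it is better precedented than the chosen key step. A9 carries the same C5 bromide and is a single hydride reduction away from 14, one step fewer than from 12.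
- *Weak points:* the contraction creates no absolute configuration; it only relays C2 of A10, so an enantioselective flavanone synthesis must be placed in front. A flavanone with a para-oxygenated 2-aryl group can lose that configuration by reversible retro-oxa-Michael ring opening under the acidic conditions the contraction needs. Migration of the C2 aryl group in place of C4a, and dehydrogenation of the heterocycle, are competing pathways that the pivalate on ring B only partly restrains.
- *Comparison:* this road wins on precedent and on the step after the key step. The chosen plan sets against it that the absolute configuration is created catalytically in the ring-forming step itself, that the labile C2 centre is never carried through strong acid, and that both fragments come in one to four steps from commercial aldehydes.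

Key step: step 6

Assumption: the facial preference of the quinine-derived squaramide toward a benzylic ylide is not established; it is written as the catalyst leading to (3S), and the quinidine-derived pseudoenantiomer would take its place if the opposite sense were found.

## Route

Step 1
Reactants: 1 5-bromo-2-hydroxy-3-methoxybenzaldehyde; 2 nitromethane
Product: 3 (E)-4-bromo-2-methoxy-6-(2-nitrovinyl)phenol
Conditions: MeNO2 (excess), NH4OAc, AcOH, 100 °C
Reagents that add atoms: none
Why: Henry (nitroaldol) condensation with dehydration in the same pot; the conjugated (E)-nitroalkene is the thermodynamic product, and ortho-hydroxybenzaldehydes are standard substrates.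

Step 2
Reactants: 4 vanillin (4-hydroxy-3-methoxybenzaldehyde)
Product: 5 3-methoxy-4-(triisopropylsilyloxy)benzaldehyde
Conditions: TIPSCl, imidazole, DMF, rt
Reagents that add atoms: triisopropylsilyl chloride, CC(C)[Si](Cl)(C(C)C)C(C)C
Why: Imidazole-promoted silylation of a phenol; the bulky triisopropylsilyl ether is chosen because it should resist carbonate and phenoxide in step 6.

Step 3
Reactants: 5 3-methoxy-4-(triisopropylsilyloxy)benzaldehyde
Product: 6 [3-methoxy-4-(triisopropylsilyloxy)phenyl]methanol
Conditions: NaBH4, MeOH, 0 °C
Reagents that add atoms: none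
Why: Borohydride reduction of an aryl aldehyde; the aryl silyl ether is stable to cold methanolic borohydride for the short reaction time.

Step 4
Reactants: 6 [3-methoxy-4-(triisopropylsilyloxy)phenyl]methanol
Product: 7 4-(bromomethyl)-2-methoxy-1-(triisopropylsilyloxy)benzene
Conditions: PBr3, Et2O, 0 °C
Reagents that add atoms: phosphorus tribromide, BrP(Br)Br
Why: Bromination of a benzylic alcohol through its phosphite ester; the electron-rich bromide is labile and should be used crude in step 5.

Step 5
Reactants: 7 4-(bromomethyl)-2-methoxy-1-(triisopropylsilyloxy)benzene; 8 tetrahydrothiophene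
Product: 9 1-[3-methoxy-4-(triisopropylsilyloxy)benzyl]tetrahydrothiophenium bromide
Conditions: tetrahydrothiophene, acetone, rt
Reagents that add atoms: none
Why: SN2 S-alkylation of a cyclic sulfide by a benzylic bromide; precipitation of the salt from acetone should pull the reversible alkylation forward.

Step 6
Reactants: 3 (E)-4-bromo-2-methoxy-6-(2-nitrovinyl)phenol; 9 1-[3-methoxy-4-(triisopropylsilyloxy)benzyl]tetrahydrothiophenium bromide
Product: 12 (2R,3S)-5-bromo-7-methoxy-2-[3-methoxy-4-(triisopropylsilyloxy)phenyl]-3-(nitromethyl)-2,3-dihydrobenzofuran (trans), via benzylic sulfonium ylide 10 (not isolated), via nitronate sulfonium betaine 11 (not isolated)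
Conditions: 9 (1.5 equiv), Cs2CO3 (2.5 equiv), quinine-derived bifunctional squaramide (from 9-amino-9-deoxy-epi-quinine and 3,5-bis(trifluoromethyl)aniline, 10 mol%), CH2Cl2, −20 °C
Reagents that add atoms: none
Why: Proposed new method: Cs2CO3 first removes the acidic phenol proton of 3 and then slowly deprotonates 9 to ylide 10, whose benzylic carbon adds to the arene-bound carbon of the nitroalkene to give betaine 11 (C2–C3 bond); the phenoxide oxygen then displaces tetrahydrothiophene at the sulfonium carbon (O1–C2 bond) and the nitronate is protonated. The closest known reaction type is the hydrogen-bond-catalysed enantioselective (4+1) annulation of 2-hydroxy-β-nitrostyrenes with carbonyl-stabilised sulfur ylides, which gives trans-2,3-dihydrobenzofurans; the extension is to a semi-stabilised benzylic ylide generated in situ. The dihydrofuran ring closes by a 5-exo-tet SN2 displacement at the former ylide carbon. C3 is set in the conjugate addition: the squaramide N–H bonds hold the nitro group and the protonated quinuclidine pairs with the phenoxide, so that one face of the alkene is left open to the ylide. C2 follows from C3: the betaine closes with inversion, its sulfonium-bearing carbon can equilibrate by reversible deprotonation, and any ionisation toward the para-silyloxybenzyl cation also collapses to the less crowded trans isomer. The step needs chemoselectivity for phenoxide O-alkylation over closure by the nitronate (through carbon to a nitrocyclopropane, through oxygen to an isoxazoline N-oxide) and over intermolecular O-benzylation of 3 by 9; the ortho position of the phenoxide (five-membered transition state), hydrogen bonding of the nitronate to the catalyst and a low stationary ylide concentration at −20 °C are relied on to secure it.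

Step 7
Reactants: 12 (2R,3S)-5-bromo-7-methoxy-2-[3-methoxy-4-(triisopropylsilyloxy)phenyl]-3-(nitromethyl)-2,3-dihydrobenzofuran
Product: 13 (2R,3R)-5-bromo-7-methoxy-2-[3-methoxy-4-(triisopropylsilyloxy)phenyl]-2,3-dihydrobenzofuran-3-carboxylic acid (trans)
Conditions: NaNO2, AcOH, DMSO, 35 °C
Reagents that add atoms: sodium nitrite, [Na+].[O-]N=O; water, O (the carboxyl oxygens come from nitrite and from the hydration stage)
Why: Nitrite-mediated oxidative Nef-type conversion of a primary nitroalkane into the carboxylic acid (nitrosation at the carbon α to the nitro group, then hydrolysis); the medium is weakly acidic, so C3 is not enolised and keeps its spatial arrangement (the descriptor becomes R only through the change in substituent priority).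

Step 8
Reactants: 13 (2R,3R)-5-bromo-7-methoxy-2-[3-methoxy-4-(triisopropylsilyloxy)phenyl]-2,3-dihydrobenzofuran-3-carboxylic acid
Product: 14 {(2R,3S)-5-bromo-7-methoxy-2-[3-methoxy-4-(triisopropylsilyloxy)phenyl]-2,3-dihydrobenzofuran-3-yl}methanol (trans)
Conditions: BH3·THF, THF, 0 °C to rt; then MeOH, aqueous work-up
Reagents that add atoms: none
Why: Chemoselective borane reduction of a carboxylic acid through its acyloxyborane; the hydride is electrophilic and the medium non-basic, so C3 cannot epimerise and the aryl bromide and silyl ether are untouched.

Step 9
Reactants: 15 3,5-dihydroxybenzaldehyde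
Product: 16 3,5-bis(tert-butyldimethylsilyloxy)benzaldehyde
Conditions: TBSCl, imidazole, DMF, rt
Reagents that add atoms: tert-butyldimethylsilyl chloride, CC(C)(C)[Si](C)(C)Cl
Why: Imidazole-promoted silylation of both phenols; silyl ethers are chosen so that ring C is unmasked together with ring B in the last step.

Step 10
Reactants: 16 3,5-bis(tert-butyldimethylsilyloxy)benzaldehyde
Product: 17 3,5-bis(tert-butyldimethylsilyloxy)styrene
Conditions: Ph3PCH3Br, KOtBu, THF, 0 °C to rt
Reagents that add atoms: methyltriphenylphosphonium bromide, C[P+](c1ccccc1)(c1ccccc1)c1ccccc1.[Br-]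
Why: Wittig methylenation of an aryl aldehyde with the non-stabilised ylide; no stereochemical issue arises for a terminal alkene.

Step 11
Reactants: 14 {(2R,3S)-5-bromo-7-methoxy-2-[3-methoxy-4-(triisopropylsilyloxy)phenyl]-2,3-dihydrobenzofuran-3-yl}methanol; 17 3,5-bis(tert-butyldimethylsilyloxy)styrene
Product: 18 {(2R,3S)-5-{(E)-2-[3,5-bis(tert-butyldimethylsilyloxy)phenyl]ethenyl}-7-methoxy-2-[3-methoxy-4-(triisopropylsilyloxy)phenyl]-2,3-dihydrobenzofuran-3-yl}methanol
Conditions: Pd2(dba)3 (2.5 mol%), [HP(t-Bu)3]BF4 (10 mol%), Cy2NMe, 1,4-dioxane, 80 °C
Reagents that add atoms: none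
Why: Heck reaction: oxidative addition of the aryl bromide to zerovalent palladium carrying a bulky electron-rich phosphine, insertion of the styrene at its terminal carbon and syn β-hydride elimination give the (E)-stilbene. The amine base and moderate temperature spare the aryl silyl ethers, and the free primary alcohol is a spectator.

Step 12
Reactants: 18 {(2R,3S)-5-{(E)-2-[3,5-bis(tert-butyldimethylsilyloxy)phenyl]ethenyl}-7-methoxy-2-[3-methoxy-4-(triisopropylsilyloxy)phenyl]-2,3-dihydrobenzofuran-3-yl}methanol
Product: 19 gnetofuran A (5-{(E)-2-[(2R,3S)-2-(4-hydroxy-3-methoxyphenyl)-3-(hydroxymethyl)-7-methoxy-2,3-dihydrobenzofuran-5-yl]ethenyl}benzene-1,3-diol)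
Conditions: Bu4NF, AcOH, THF, 0 °C to rt
Reagents that add atoms: none
Why: Fluoride-mediated cleavage of the three aryl silyl ethers; acetic acid buffers the phenoxides, so the para-hydroxybenzyl ether at C2 should not open through a quinone methide and the resorcinol stilbene is not exposed to base.

## Compound list

1 | 5-bromo-2-hydroxy-3-methoxybenzaldehyde | COc1cc(Br)cc(C=O)c1O | starting material
2 | nitromethane | C[N+](=O)[O-] | starting material
3 | (E)-4-bromo-2-methoxy-6-(2-nitrovinyl)phenol | COc1cc(Br)cc(/C=C/[N+](=O)[O-])c1O | intermediate
4 | vanillin (4-hydroxy-3-methoxybenzaldehyde) | COc1cc(C=O)ccc1O | starting material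
5 | 3-methoxy-4-(triisopropylsilyloxy)benzaldehyde | COc1cc(C=O)ccc1O[Si](C(C)C)(C(C)C)C(C)C | intermediate
6 | [3-methoxy-4-(triisopropylsilyloxy)phenyl]methanol | COc1cc(CO)ccc1O[Si](C(C)C)(C(C)C)C(C)C | intermediate
7 | 4-(bromomethyl)-2-methoxy-1-(triisopropylsilyloxy)benzene | COc1cc(CBr)ccc1O[Si](C(C)C)(C(C)C)C(C)C | intermediate
8 | tetrahydrothiophene | C1CCSC1 | starting material
9 | 1-[3-methoxy-4-(triisopropylsilyloxy)benzyl]tetrahydrothiophenium bromide | COc1cc(C[S+]2CCCC2)ccc1O[Si](C(C)C)(C(C)C)C(C)C.[Br-] | intermediate
10 | (tetrahydrothiophenium-1-yl)[3-methoxy-4-(triisopropylsilyloxy)phenyl]methanide (benzylic sulfonium ylide) | COc1cc([CH-][S+]2CCCC2)ccc1O[Si](C(C)C)(C(C)C)C(C)C | intermediate (not isolated)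
11 | 1-{(1S,2S)-2-(5-bromo-2-hydroxy-3-methoxyphenyl)-1-[3-methoxy-4-(triisopropylsilyloxy)phenyl]-3-nitronatopropyl}tetrahydrothiophenium (betaine; C-1 becomes C2 and C-2 becomes C3 of the ring) | COc1cc([C@@H]([S+]2CCCC2)[C@H](C=[N+]([O-])[O-])c2cc(Br)cc(OC)c2O)ccc1O[Si](C(C)C)(C(C)C)C(C)C | intermediate (not isolated)
12 | (2R,3S)-5-bromo-7-methoxy-2-[3-methoxy-4-(triisopropylsilyloxy)phenyl]-3-(nitromethyl)-2,3-dihydrobenzofuran (trans) | COc1cc([C@@H]2Oc3c(OC)cc(Br)cc3[C@H]2C[N+](=O)[O-])ccc1O[Si](C(C)C)(C(C)C)C(C)C | intermediate
13 | (2R,3R)-5-bromo-7-methoxy-2-[3-methoxy-4-(triisopropylsilyloxy)phenyl]-2,3-dihydrobenzofuran-3-carboxylic acid (trans) | COc1cc([C@@H]2Oc3c(OC)cc(Br)cc3[C@H]2C(=O)O)ccc1O[Si](C(C)C)(C(C)C)C(C)C | intermediate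
14 | {(2R,3S)-5-bromo-7-methoxy-2-[3-methoxy-4-(triisopropylsilyloxy)phenyl]-2,3-dihydrobenzofuran-3-yl}methanol (trans) | COc1cc([C@@H]2Oc3c(OC)cc(Br)cc3[C@H]2CO)ccc1O[Si](C(C)C)(C(C)C)C(C)C | intermediate
15 | 3,5-dihydroxybenzaldehyde | O=Cc1cc(O)cc(O)c1 | starting material
16 | 3,5-bis(tert-butyldimethylsilyloxy)benzaldehyde | O=Cc1cc(O[Si](C)(C)C(C)(C)C)cc(O[Si](C)(C)C(C)(C)C)c1 | intermediate
17 | 3,5-bis(tert-butyldimethylsilyloxy)styrene | C=Cc1cc(O[Si](C)(C)C(C)(C)C)cc(O[Si](C)(C)C(C)(C)C)c1 | intermediate
18 | {(2R,3S)-5-{(E)-2-[3,5-bis(tert-butyldimethylsilyloxy)phenyl]ethenyl}-7-methoxy-2-[3-methoxy-4-(triisopropylsilyloxy)phenyl]-2,3-dihydrobenzofuran-3-yl}methanol | COc1cc([C@@H]2Oc3c(OC)cc(/C=C/c4cc(O[Si](C)(C)C(C)(C)C)cc(O[Si](C)(C)C(C)(C)C)c4)cc3[C@H]2CO)ccc1O[Si](C(C)C)(C(C)C)C(C)C | intermediate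
19 | gnetofuran A, 5-{(E)-2-[(2R,3S)-2-(4-hydroxy-3-methoxyphenyl)-3-(hydroxymethyl)-7-methoxy-2,3-dihydrobenzofuran-5-yl]ethenyl}benzene-1,3-diol | COc1cc([C@@H]2Oc3c(OC)cc(/C=C/c4cc(O)cc(O)c4)cc3[C@H]2CO)ccc1O | target

## Step count and risk

Total step count: 12. Longest linear sequence: 9 steps (steps 2, 3, 4, 5, 6, 7, 8, 11 and 12, from vanillin 4).

**Step 6 (key step, proposed new method).**
- *What may go wrong:* the semi-stabilised ylide is far more basic than the carbonyl-stabilised ylides of the precedent. Proton transfer from the phenol can quench it, and the resulting phenoxide deactivates the acceptor. Addition through a caesium phenoxide outside the chiral pocket would give poor facial selectivity. Closure through the nitronate (cyclopropanation, or O-alkylation to an isoxazoline N-oxide), direct O-benzylation of the phenoxide by the sulfonium salt, and decay of the ylide by rearrangement or silyl loss are further losses.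
- *Fallback (known chemistry):* enantioselective intramolecular C–H insertion of an aryldiazoacetate, setting out from 3 and 7 and returning at 14. O-Alkylation of 3 with 7 (K2CO3, DMF) would give the O-benzyl nitrostyrene F1. Conjugate reduction (NaBH4, THF/MeOH) gives the nitroethyl arene F2, and the nitrite oxidation of step 7 gives the arylacetic acid F3. Esterification (MeI, K2CO3) gives the methyl ester F4, and diazo transfer (p-acetamidobenzenesulfonyl azide, DBU) gives the aryldiazoacetate F5. A chiral dirhodium tetracarboxylate such as Rh2(S-PTTL)4, or its enantiomer as required for (2R), should insert the carbenoid into the benzylic C–H bond of the ether to give the cis ester F6. Base-mediated epimerisation at C3 (DBU, toluene) leads to the trans ester F7, and LiBH4 reduction gives 14.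

**Step 5.**
- *What may go wrong:* reversal of the S-alkylation by bromide and solvolytic loss of tetrahydrothiophene through the para-silyloxybenzyl cation during isolation or storage; the same lability affects bromide 7 in step 4.
- *Fallback:* from alcohol 6, dehydrative S-alkylation with tetrahydrothiophene and TfOH (1 equiv) in CH2Cl2 at 0 °C, with no halide at any stage, would give the sulfonium triflate F8 with a non-nucleophilic counter-ion. Deprotonation of F8 under the conditions of step 6 gives the same ylide 10, where the route is rejoined.

**Step 7.**
- *What may go wrong:* nitrosation of the electron-rich rings by the nitrous acid medium, stalling at intermediate oxidation levels at the hindered carbon, or acid-promoted ionisation of the C2–O1 bond.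
- *Fallback:* from 12, a reductive Nef reaction: the nitronate (NaOMe, MeOH, 0 °C) is added to aqueous TiCl3 (trivalent titanium) buffered with NH4OAc, giving the trans aldehyde F9. F9 is reduced at once with NaBH4 at 0 °C to 14, bypassing 13.

**Step 11.**
- *What may go wrong:* slow oxidative addition to the electron-rich bromide with catalyst decay, arylation at the internal alkene carbon, and thermal loss of aryl silyl groups.
- *Fallback:* from 17, cross-metathesis with vinylboronic acid pinacol ester (second-generation Grubbs catalyst, CH2Cl2, 40 °C) would give the (E)-styrylboronate F10. Suzuki–Miyaura coupling of F10 with 14 (Pd(dppf)Cl2, K3PO4, dioxane/water, 70 °C) forms the same bond by transmetalation and returns to the route at 18.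

## Further compounds

F1 | step 6 | (E)-5-bromo-1-methoxy-2-{[3-methoxy-4-(triisopropylsilyloxy)benzyl]oxy}-3-(2-nitrovinyl)benzene | COc1cc(Br)cc(/C=C/[N+](=O)[O-])c1OCc1ccc(O[Si](C(C)C)(C(C)C)C(C)C)c(OC)c1
F2 | step 6 | 5-bromo-1-methoxy-2-{[3-methoxy-4-(triisopropylsilyloxy)benzyl]oxy}-3-(2-nitroethyl)benzene | COc1cc(Br)cc(CC[N+](=O)[O-])c1OCc1ccc(O[Si](C(C)C)(C(C)C)C(C)C)c(OC)c1
F3 | step 6 | 2-(5-bromo-3-methoxy-2-{[3-methoxy-4-(triisopropylsilyloxy)benzyl]oxy}phenyl)acetic acid | COc1cc(Br)cc(CC(=O)O)c1OCc1ccc(O[Si](C(C)C)(C(C)C)C(C)C)c(OC)c1
F4 | step 6 | methyl 2-(5-bromo-3-methoxy-2-{[3-methoxy-4-(triisopropylsilyloxy)benzyl]oxy}phenyl)acetate | COC(=O)Cc1cc(Br)cc(OC)c1OCc1ccc(O[Si](C(C)C)(C(C)C)C(C)C)c(OC)c1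
F5 | step 6 | methyl 2-(5-bromo-3-methoxy-2-{[3-methoxy-4-(triisopropylsilyloxy)benzyl]oxy}phenyl)-2-diazoacetate | COC(=O)C(=[N+]=[N-])c1cc(Br)cc(OC)c1OCc1ccc(O[Si](C(C)C)(C(C)C)C(C)C)c(OC)c1
F6 | step 6 | methyl (2R,3S)-cis-5-bromo-7-methoxy-2-[3-methoxy-4-(triisopropylsilyloxy)phenyl]-2,3-dihydrobenzofuran-3-carboxylate | COc1cc([C@@H]2Oc3c(OC)cc(Br)cc3[C@@H]2C(=O)OC)ccc1O[Si](C(C)C)(C(C)C)C(C)C
F7 | step 6 | methyl (2R,3R)-trans-5-bromo-7-methoxy-2-[3-methoxy-4-(triisopropylsilyloxy)phenyl]-2,3-dihydrobenzofuran-3-carboxylate | COc1cc([C@@H]2Oc3c(OC)cc(Br)cc3[C@H]2C(=O)OC)ccc1O[Si](C(C)C)(C(C)C)C(C)C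
F8 | step 5 | 1-[3-methoxy-4-(triisopropylsilyloxy)benzyl]tetrahydrothiophenium trifluoromethanesulfonate | COc1cc(C[S+]2CCCC2)ccc1O[Si](C(C)C)(C(C)C)C(C)C.[O-]S(=O)(=O)C(F)(F)F
F9 | step 7 | (2R,3R)-trans-5-bromo-7-methoxy-2-[3-methoxy-4-(triisopropylsilyloxy)phenyl]-2,3-dihydrobenzofuran-3-carbaldehyde | COc1cc([C@@H]2Oc3c(OC)cc(Br)cc3[C@H]2C=O)ccc1O[Si](C(C)C)(C(C)C)C(C)C
F10 | step 11 | (E)-2-{2-[3,5-bis(tert-butyldimethylsilyloxy)phenyl]ethenyl}-4,4,5,5-tetramethyl-1,3,2-dioxaborolane | CC(C)(C)[Si](C)(C)Oc1cc(/C=C/B2OC(C)(C)C(C)(C)O2)cc(O[Si](C)(C)C(C)(C)C)c1
A1 | alternative 1 | methyl (2R,3S)-trans-3-(hydroxymethyl)-7-methoxy-2-[3-methoxy-4-(triisopropylsilyloxy)phenyl]-2,3-dihydrobenzofuran-5-carboxylate | COc1cc([C@@H]2Oc3c(OC)cc(C(=O)OC)cc3[C@H]2CO)ccc1O[Si](C(C)C)(C(C)C)C(C)C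
A2 | alternative 1 | methyl 4-(tert-butyldimethylsilyloxy)-3-methoxy-5-{(E)-2-[3-methoxy-4-(triisopropylsilyloxy)phenyl]ethenyl}benzoate | COC(=O)c1cc(OC)c(O[Si](C)(C)C(C)(C)C)c(/C=C/c2ccc(O[Si](C(C)C)(C(C)C)C(C)C)c(OC)c2)c1
A3 | alternative 1 | formaldehyde | C=O
A4 | alternative 2 | (S)-2-{1-[5-(1,3-dioxolan-2-yl)-3-methoxy-2-(methoxymethoxy)phenyl]-2-[3-methoxy-4-(methoxymethoxy)phenyl]ethyl}-4,4,5,5-tetramethyl-1,3,2-dioxaborolane | COc1cc(C[C@H](B2OC(C)(C)C(C)(C)O2)c2cc(C3OCCO3)cc(OC)c2OCOC)ccc1OCOC
A5 | alternative 2 | 4,4,5,5-tetramethyl-2-vinyl-1,3,2-dioxaborolane | C=CB1OC(C)(C)C(C)(C)O1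
A6 | alternative 2 | [5-(1,3-dioxolan-2-yl)-3-methoxy-2-(methoxymethoxy)phenyl]lithium | [Li]c1cc(C2OCCO2)cc(OC)c1OCOC
A7 | alternative 2 | lithium [5-(1,3-dioxolan-2-yl)-3-methoxy-2-(methoxymethoxy)phenyl](vinyl)(pinacolato)borate | [Li+].C=C[B-]1(OC(C)(C)C(C)(C)O1)c1cc(C2OCCO2)cc(OC)c1OCOC
A8 | alternative 2 | 3-methoxy-4-(methoxymethoxy)phenyl trifluoromethanesulfonate | COc1cc(OS(=O)(=O)C(F)(F)F)ccc1OCOC
A9 | alternative 3 | methyl (2R,3R)-trans-5-bromo-7-methoxy-2-[3-methoxy-4-(pivaloyloxy)phenyl]-2,3-dihydrobenzofuran-3-carboxylate | COc1cc([C@@H]2Oc3c(OC)cc(Br)cc3[C@H]2C(=O)OC)ccc1OC(=O)C(C)(C)C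
A10 | alternative 3 | (R)-6-bromo-8-methoxy-2-[3-methoxy-4-(pivaloyloxy)phenyl]chroman-4-one | COc1cc([C@H]2CC(=O)c3cc(Br)cc(OC)c3O2)ccc1OC(=O)C(C)(C)C
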